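**Retrosynthetic overview**
1. The 1,2-dioxepane is opened to an 11-hydroperoxy-15,16-dial (peroxy-hemiacetal ring–chain tautomer); the hydroperoxide comes from γ-oxygenation of an (E)-enal side chain attached by Wittig olefination at C12.
2. The decalin is traced back (C4 formyl to methyl, ring-A alkene to alkane) to the adduct of an intramolecular Diels–Alder reaction that disconnects C3–C4 and C5–C10 of an acyclic (2E,8E)-undeca-2,8,10-trienal.
3. Enabling feature: ring A is a cyclohexane lying between two quaternary carbons, C4 (gem-dimethyl) and C10 (angular methyl), trans-fused to ring B along C5–C10. Writing one C4 methyl as CHO and C1–C2 as C=C makes ring A the cyclohexene of a [4+2] reaction whose enal (C4=C5) and diene (C10=C1–C2=C3) are joined by C6–C9, which already carry the 7-oxygen, the C8 methylene and the C9 branch.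
4. The trienal comes from a simple enal: C9 by asymmetric conjugate alkynylation, the diene by carboalumination/iodination and Stille coupling, C17 by α-methylenation, C7 by asymmetric allylboration, and the enal by cross-metathesis with methacrolein.
5. Ring order: rings A and B together (step 12), the peroxide ring last (step 21).

Key step: step 12

Remark 1: C15 is a peroxy-hemiacetal carbon and is taken to equilibrate; the (15R) epimer is assumed to be the thermodynamically preferred one.
Remark 2: the sense of induction assigned to the ligand in step 3 and to the allylborane in step 8 follows the usual models for these reagents; if either proves opposite, the antipodal ligand or borane is used.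

**Route**

Step 1
Reactants: 1 but-3-en-1-ol; 2 4-methoxybenzyl chloride
Product: 3 1-[(but-3-en-1-yloxy)methyl]-4-methoxybenzene
Conditions: NaH, Bu4NI (cat.), THF/DMF, 0 °C to rt
Reagents that add atoms: 4-methoxybenzyl chloride (2), COc1ccc(CCl)cc1
Why: Williamson etherification of the primary alkoxide with a benzylic chloride, which creates no stereocenter.

Step 2
Reactants: 3 1-[(but-3-en-1-yloxy)methyl]-4-methoxybenzene; 4 (E)-but-2-enal
Product: 5 (E)-5-[(4-methoxybenzyl)oxy]pent-2-enal
Conditions: second-generation Grubbs catalyst RuCl2(=CHPh)(PCy3)(SIMes) (3 mol%), CH2Cl2, 40 °C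
Reagents that add atoms: (E)-but-2-enal (4), C/C=C/C=O
Why: Olefin cross-metathesis of a terminal alkene with crotonaldehyde should give the conjugated (E)-enal as the thermodynamic product.

Step 3
Reactants: 5 (E)-5-[(4-methoxybenzyl)oxy]pent-2-enal; 6 ethynyltriisopropylsilane
Product: 8 (R)-3-{2-[(4-methoxybenzyl)oxy]ethyl}-5-(triisopropylsilyl)pent-4-yn-1-ol, via alkynyl aldehyde 7 (not isolated)
Conditions: [Rh(OAc)(C2H4)2]2 (2.5 mol%), (R)-DTBM-SEGPHOS (6 mol%), MeOH, 40 °C; then NaBH4, 0 °C
Reagents that add atoms: ethynyltriisopropylsilane (6), C#C[Si](C(C)C)(C(C)C)C(C)C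
Why: Rhodium-catalysed asymmetric conjugate alkynylation of a β-alkyl enal with a bulky silylacetylene should set C9 by ligand-controlled facial selection in the alkynylrhodium insertion, and the in-flask borohydride reduction stores the aldehyde as an alcohol for the organoaluminium step.

Step 4
Reactants: 8 (R)-3-{2-[(4-methoxybenzyl)oxy]ethyl}-5-(triisopropylsilyl)pent-4-yn-1-ol
Product: 9 (R)-3-{2-[(4-methoxybenzyl)oxy]ethyl}pent-4-yn-1-ol
Conditions: Bu4NF, THF, 0 °C to rt
Reagents that add atoms: none
Why: Fluoride-induced cleavage of the alkynyl C–Si bond should free the terminal alkyne without touching the ether or the stereocenter.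

Step 5
Reactants: 9 (R)-3-{2-[(4-methoxybenzyl)oxy]ethyl}pent-4-yn-1-ol
Product: 11 (R,E)-5-iodo-3-{2-[(4-methoxybenzyl)oxy]ethyl}-4-methylpent-4-en-1-ol, via alkenylalane 10 (not isolated)
Conditions: AlMe3 (3 equiv), Cp2ZrCl2 (25 mol%), CH2Cl2, 0 °C to rt; then I2, THF, −30 to 0 °C
Reagents that add atoms: trimethylaluminium, C[Al](C)C; iodine, II
Why: Zirconium-catalysed syn-carboalumination of the terminal alkyne (methyl to the internal carbon) followed by iodinolysis with retention should give the (E)-trisubstituted vinyl iodide, the hydroxyl being carried as its aluminium alkoxide.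

Step 6
Reactants: 11 (R,E)-5-iodo-3-{2-[(4-methoxybenzyl)oxy]ethyl}-4-methylpent-4-en-1-ol
Product: 12 (S,E)-5-iodo-3-{2-[(4-methoxybenzyl)oxy]ethyl}-4-methylpent-4-enal
Conditions: Dess–Martin periodinane, NaHCO3, CH2Cl2, 0 °C to rt
Reagents that add atoms: none
Why: Dess–Martin oxidation of the primary alcohol gives the aldehyde, whose stereocenter is β to the carbonyl and cannot epimerize.

Step 7
Reactants: 12 (S,E)-5-iodo-3-{2-[(4-methoxybenzyl)oxy]ethyl}-4-methylpent-4-enal
Product: 13 (S,E)-5-iodo-3-{2-[(4-methoxybenzyl)oxy]ethyl}-4-methyl-2-methylidenepent-4-enal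
Conditions: aq. CH2O (37%), pyrrolidine (10 mol%), propionic acid (10 mol%), i-PrOH, 45 °C
Reagents that add atoms: formaldehyde, C=O
Why: Amine-catalysed Mannich-type α-methylenation of the aldehyde (enamine addition to formaldehyde iminium, then elimination) installs C17 on C8.

Step 8
Reactants: 13 (S,E)-5-iodo-3-{2-[(4-methoxybenzyl)oxy]ethyl}-4-methyl-2-methylidenepent-4-enal
Product: 14 (4S,6S,7E)-8-iodo-6-{2-[(4-methoxybenzyl)oxy]ethyl}-7-methyl-5-methylideneocta-1,7-dien-4-ol
Conditions: (−)-Ipc2BOMe [from (+)-α-pinene], CH2=CHCH2MgBr, Et2O, −78 °C to rt; then 13, −78 °C; then NaOH, H2O2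
Reagents that add atoms: allylmagnesium bromide, C=CC[Mg]Br
Why: Asymmetric allylboration through a chair-like six-membered transition state under control of the isopinocampheyl groups should deliver allyl to the si face of the aldehyde and set the (S) carbinol that becomes C7.

Step 9
Reactants: 14 (4S,6S,7E)-8-iodo-6-{2-[(4-methoxybenzyl)oxy]ethyl}-7-methyl-5-methylideneocta-1,7-dien-4-ol
Product: 15 tert-butyldimethylsilyl ether of 14
Conditions: TBSOTf, 2,6-lutidine, CH2Cl2, −78 °C
Reagents that add atoms: tert-butyldimethylsilyl triflate, CC(C)(C)[Si](C)(C)OS(=O)(=O)C(F)(F)F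
Why: Silylation of the hindered secondary allylic alcohol with a silyl triflate protects the 7-oxygen for the Lewis-acid and base steps ahead.

Step 10
Reactants: 15 tert-butyldimethylsilyl ether of 14; 16 2-methylprop-2-enal
Product: 17 (2E,5S,7S,8E)-5-[(tert-butyldimethylsilyl)oxy]-9-iodo-7-{2-[(4-methoxybenzyl)oxy]ethyl}-2,8-dimethyl-6-methylidenenona-2,8-dienal
Conditions: second-generation Hoveyda–Grubbs catalyst RuCl2(=CH-2-(i-PrO)C6H4)(SIMes) (5 mol%), methacrolein (excess), CH2Cl2, 40 °C
Reagents that add atoms: 2-methylprop-2-enal (16), C=C(C)C=O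
Why: Cross-metathesis of the monosubstituted alkene with methacrolein should give the (E)-2-methyl enal, the hindered 1,1-disubstituted alkene and the trisubstituted vinyl iodide being inert metathesis partners.

Step 11
Reactants: 17 (2E,5S,7S,8E)-5-[(tert-butyldimethylsilyl)oxy]-9-iodo-7-{2-[(4-methoxybenzyl)oxy]ethyl}-2,8-dimethyl-6-methylidenenona-2,8-dienal; 18 tributyl(vinyl)stannane
Product: 19 (2E,5S,7R,8E)-5-[(tert-butyldimethylsilyl)oxy]-7-{2-[(4-methoxybenzyl)oxy]ethyl}-2,8-dimethyl-6-methylideneundeca-2,8,10-trienal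
Conditions: Pd2(dba)3 (2.5 mol%), AsPh3 (20 mol%), NMP, 40 °C
Reagents that add atoms: tributyl(vinyl)stannane (18), C=C[Sn](CCCC)(CCCC)CCCC
Why: Stille coupling of the vinyl iodide proceeds with retention of geometry and completes the (E)-diene under neutral conditions that the enal tolerates.

Step 12
Reactants: 19 (2E,5S,7R,8E)-5-[(tert-butyldimethylsilyl)oxy]-7-{2-[(4-methoxybenzyl)oxy]ethyl}-2,8-dimethyl-6-methylideneundeca-2,8,10-trienal
Product: 20 7β-(tert-butyldimethylsilyloxy)-12-(4-methoxybenzyloxy)-13,14,15,16-tetranorlabda-1,8(17)-dien-18-al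
Conditions: Me2AlCl (1.5 equiv), CH2Cl2, −78 to −20 °C
Reagents that add atoms: none
Why: The aluminium-complexed (E)-2-methyl enal (C4=C5) and the tethered (E)-diene (C10=C1–C2=C3) should combine in a concerted, asynchronous type 1 intramolecular Diels–Alder reaction in which the C5–C10 bond is more advanced than the C3–C4 bond. The closest known reaction type is the Lewis-acid-promoted cyclization of (2E)-2-methyl-2,8,10-trienals to trans-decalins that carry a quaternary C(CH3)(CHO) centre. Ring A closes as the cyclohexene of the [4+2] event, and ring B closes at the same time through the four-atom tether C6–C9 in a chair-like six-membered arrangement with the formyl group endo. C5 and C10 should come out trans because the endo transition state places the tether exo on the dienophile while the inside methyl of the diene becomes the axial angular methyl; the diene face is chosen by C7 and C9, whose cis-1,3 silyloxy and side-chain groups are both equatorial in only one chair and syn-diaxial in the other; C4 (formyl equatorial, from the E enal) is a transient stereocenter erased in step 13. The step needs trans over cis fusion and one π-face, and the substrate secures both through the endo preference of the aluminium-bound formyl group and the (5S,7R) pair of tether substituents. Regiochemistry is fixed by the tether, and the exocyclic 1,1-disubstituted alkene is unactivated and geometrically unable to compete.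

Step 13
Reactants: 20 7β-(tert-butyldimethylsilyloxy)-12-(4-methoxybenzyloxy)-13,14,15,16-tetranorlabda-1,8(17)-dien-18-al
Product: 22 7β-(tert-butyldimethylsilyloxy)-12-(4-methoxybenzyloxy)-13,14,15,16-tetranorlabda-1,8(17)-diene, via N-silyl hydrazone 21 (not isolated)
Conditions: TBSNHNHTBS, Sc(OTf)3 (1 mol%), CH2Cl2, rt; then KOt-Bu, t-BuOH, DMSO, rt to 50 °C
Reagents that add atoms: none
Why: Wolff–Kishner reduction through the N-silyl hydrazone turns the activating formyl group into the second C4 methyl under mild base and removes the C4 stereocenter.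

Step 14
Reactants: 22 7β-(tert-butyldimethylsilyloxy)-12-(4-methoxybenzyloxy)-13,14,15,16-tetranorlabda-1,8(17)-diene
Product: 23 7β-(tert-butyldimethylsilyloxy)-12-(4-methoxybenzyloxy)-13,14,15,16-tetranorlabd-8(17)-ene
Conditions: H2 (1 atm), RhCl(PPh3)3 (10 mol%), benzene/EtOH, rt
Reagents that add atoms: none
Why: Homogeneous hydrogenation with RhCl(PPh3)3 should reduce the cis-disubstituted ring-A alkene (as in selective 1,2-reduction of steroidal 1,4-dienones) while the exocyclic alkene, flanked by the silyloxy carbon and the C9 branch, is too hindered to bind rhodium.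

Step 15
Reactants: 23 7β-(tert-butyldimethylsilyloxy)-12-(4-methoxybenzyloxy)-13,14,15,16-tetranorlabd-8(17)-ene
Product: 24 7β-(tert-butyldimethylsilyloxy)-13,14,15,16-tetranorlabd-8(17)-en-12-ol
Conditions: DDQ, CH2Cl2/pH 7 buffer, 0 °C
Reagents that add atoms: none
Why: Oxidative cleavage of the 4-methoxybenzyl ether by DDQ (benzylic hydride abstraction, hydrolysis of the oxocarbenium ion) frees the primary alcohol and leaves the silyl ether and the alkene intact.

Step 16
Reactants: 24 7β-(tert-butyldimethylsilyloxy)-13,14,15,16-tetranorlabd-8(17)-en-12-ol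
Product: 25 7β-(tert-butyldimethylsilyloxy)-13,14,15,16-tetranorlabd-8(17)-en-12-al
Conditions: Dess–Martin periodinane, NaHCO3, CH2Cl2, 0 °C to rt
Reagents that add atoms: none
Why: Dess–Martin oxidation gives the C12 aldehyde, in which C9 is β to the carbonyl and configurationally safe.

Step 17
Reactants: 26 3-bromo-1,1-dimethoxypropane; 27 triphenylphosphine
Product: 28 (3,3-dimethoxypropyl)triphenylphosphonium bromide
Conditions: MeCN, reflux
Reagents that add atoms: triphenylphosphine (27), c1ccc(cc1)P(c1ccccc1)c1ccccc1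
Why: SN2 quaternization of triphenylphosphine by the primary bromide.

Step 18
Reactants: 28 (3,3-dimethoxypropyl)triphenylphosphonium bromide; 29 ethyl formate
Product: 30 4,4-dimethoxy-2-(triphenyl-λ5-phosphanylidene)butanal
Conditions: KOt-Bu, THF, 0 °C; then HCO2Et, 0 °C to rt
Reagents that add atoms: ethyl formate (29), CCOC=O
Why: C-Formylation of the phosphorus ylide by acyl substitution on ethyl formate, the expelled ethoxide deprotonating the acylphosphonium ion to the stabilized formyl ylide.

Step 19
Reactants: 25 7β-(tert-butyldimethylsilyloxy)-13,14,15,16-tetranorlabd-8(17)-en-12-al; 30 4,4-dimethoxy-2-(triphenyl-λ5-phosphanylidene)butanal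
Product: 31 (12E)-7β-(tert-butyldimethylsilyloxy)-15,15-dimethoxylabda-8(17),12-dien-16-al
Conditions: toluene, 90 °C
Reagents that add atoms: ylide 30, O=CC(CC(OC)OC)=P(c1ccccc1)(c1ccccc1)c1ccccc1
Why: Wittig olefination with a stabilized α-formyl ylide should give the (E)-2-substituted enal (C11 trans to the formyl group) and react only with the saturated aldehyde.

Step 20
Reactants: 31 (12E)-7β-(tert-butyldimethylsilyloxy)-15,15-dimethoxylabda-8(17),12-dien-16-al
Product: 32 (11S,12E)-11-hydroperoxy-7β-(tert-butyldimethylsilyloxy)-15,15-dimethoxylabda-8(17),12-dien-16-al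
Conditions: KN(SiMe3)2, THF, −78 °C, O2 (1 atm); then AcOH, −78 °C
Reagents that add atoms: dioxygen, O=O
Why: Proposed new method: γ-deprotonation at C11 (the only position conjugated with the C16 aldehyde, C15 being masked as its acetal) should give the s-trans potassium dienolate, which combines with triplet oxygen at its γ-terminus by electron transfer and radical recombination and returns the conjugated (E)-enal bearing a C11 hydroperoxide after the cold acidic quench; in the rotamer with C9–H eclipsing the C11=C12 bond the quaternary C10 shields one face, so oxygen should enter anti to C10 and give 11S; the closest known reaction type is the base-mediated γ-hydroperoxidation of α,β-unsaturated ketones and butenolides through their dienolates, together with the autoxidation of steroidal dienol ethers.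

Step 21
Reactants: 32 (11S,12E)-11-hydroperoxy-7β-(tert-butyldimethylsilyloxy)-15,15-dimethoxylabda-8(17),12-dien-16-al
Product: 34 CNP0269954.2 [(11S,15R)-11,15-epidioxy-7β,15-dihydroxylabda-8(17),12-dien-16-al], via hydroperoxy dialdehyde 33 (not isolated)
Conditions: HF (48% aq.), MeCN/H2O, 0 °C to rt
Reagents that add atoms: water, O
Why: Aqueous HF cleaves the silyl ether and hydrolyses the dimethyl acetal, and the C11 hydroperoxide then adds to the C15 aldehyde (ring–chain tautomerism to the seven-membered peroxy-hemiacetal), with C15 expected to settle under thermodynamic control.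

**Compound list**
1 | but-3-en-1-ol | C=CCCO | starting material
2 | 4-methoxybenzyl chloride | COc1ccc(CCl)cc1 | starting material
3 | 1-[(but-3-en-1-yloxy)methyl]-4-methoxybenzene | C=CCCOCc1ccc(OC)cc1 | intermediate
4 | (E)-but-2-enal | C/C=C/C=O | starting material
5 | (E)-5-[(4-methoxybenzyl)oxy]pent-2-enal | O=C/C=C/CCOCc1ccc(OC)cc1 | intermediate
6 | ethynyltriisopropylsilane | C#C[Si](C(C)C)(C(C)C)C(C)C | starting material
7 | (S)-3-{2-[(4-methoxybenzyl)oxy]ethyl}-5-(triisopropylsilyl)pent-4-ynal | O=CC[C@@H](C#C[Si](C(C)C)(C(C)C)C(C)C)CCOCc1ccc(OC)cc1 | intermediate (not isolated)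
8 | (R)-3-{2-[(4-methoxybenzyl)oxy]ethyl}-5-(triisopropylsilyl)pent-4-yn-1-ol | OCC[C@@H](C#C[Si](C(C)C)(C(C)C)C(C)C)CCOCc1ccc(OC)cc1 | intermediate
9 | (R)-3-{2-[(4-methoxybenzyl)oxy]ethyl}pent-4-yn-1-ol | OCC[C@@H](C#C)CCOCc1ccc(OC)cc1 | intermediate
10 | (E)-alkenyl(dimethyl)alane from 9, hydroxyl as dimethylaluminium alkoxide | O([Al](C)C)CC[C@@H](/C(C)=C/[Al](C)C)CCOCc1ccc(OC)cc1 | intermediate (not isolated)
11 | (R,E)-5-iodo-3-{2-[(4-methoxybenzyl)oxy]ethyl}-4-methylpent-4-en-1-ol | OCC[C@@H](/C(C)=C/I)CCOCc1ccc(OC)cc1 | intermediate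
12 | (S,E)-5-iodo-3-{2-[(4-methoxybenzyl)oxy]ethyl}-4-methylpent-4-enal | O=CC[C@@H](/C(C)=C/I)CCOCc1ccc(OC)cc1 | intermediate
13 | (S,E)-5-iodo-3-{2-[(4-methoxybenzyl)oxy]ethyl}-4-methyl-2-methylidenepent-4-enal | O=CC(=C)[C@@H](/C(C)=C/I)CCOCc1ccc(OC)cc1 | intermediate
14 | (4S,6S,7E)-8-iodo-6-{2-[(4-methoxybenzyl)oxy]ethyl}-7-methyl-5-methylideneocta-1,7-dien-4-ol | C=CC[C@H](O)C(=C)[C@@H](/C(C)=C/I)CCOCc1ccc(OC)cc1 | intermediate
15 | tert-butyldimethylsilyl ether of 14 | C=CC[C@H](O[Si](C)(C)C(C)(C)C)C(=C)[C@@H](/C(C)=C/I)CCOCc1ccc(OC)cc1 | intermediate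
16 | 2-methylprop-2-enal | C=C(C)C=O | starting material
17 | (2E,5S,7S,8E)-5-[(tert-butyldimethylsilyl)oxy]-9-iodo-7-{2-[(4-methoxybenzyl)oxy]ethyl}-2,8-dimethyl-6-methylidenenona-2,8-dienal | O=C/C(C)=C/C[C@H](O[Si](C)(C)C(C)(C)C)C(=C)[C@@H](/C(C)=C/I)CCOCc1ccc(OC)cc1 | intermediate
18 | tributyl(vinyl)stannane | C=C[Sn](CCCC)(CCCC)CCCC | starting material
19 | (2E,5S,7R,8E)-5-[(tert-butyldimethylsilyl)oxy]-7-{2-[(4-methoxybenzyl)oxy]ethyl}-2,8-dimethyl-6-methylideneundeca-2,8,10-trienal | O=C/C(C)=C/C[C@H](O[Si](C)(C)C(C)(C)C)C(=C)[C@@H](/C(C)=C/C=C)CCOCc1ccc(OC)cc1 | intermediate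
20 | 7β-(tert-butyldimethylsilyloxy)-12-(4-methoxybenzyloxy)-13,14,15,16-tetranorlabda-1,8(17)-dien-18-al (4α-formyl, 5α-H, 9α-H, 10β-methyl) | C=C1[C@H](CCOCc3ccc(OC)cc3)[C@@]2(C)C=CC[C@@](C)(C=O)[C@@H]2C[C@@H]1O[Si](C)(C)C(C)(C)C | intermediate
21 | N-(tert-butyldimethylsilyl)hydrazone of 20 | C=C1[C@H](CCOCc3ccc(OC)cc3)[C@@]2(C)C=CC[C@@](C)(/C=N/N[Si](C)(C)C(C)(C)C)[C@@H]2C[C@@H]1O[Si](C)(C)C(C)(C)C | intermediate (not isolated)
22 | 7β-(tert-butyldimethylsilyloxy)-12-(4-methoxybenzyloxy)-13,14,15,16-tetranorlabda-1,8(17)-diene | C=C1[C@H](CCOCc3ccc(OC)cc3)[C@@]2(C)C=CCC(C)(C)[C@@H]2C[C@@H]1O[Si](C)(C)C(C)(C)C | intermediate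
23 | 7β-(tert-butyldimethylsilyloxy)-12-(4-methoxybenzyloxy)-13,14,15,16-tetranorlabd-8(17)-ene | C=C1[C@H](CCOCc3ccc(OC)cc3)[C@@]2(C)CCCC(C)(C)[C@@H]2C[C@@H]1O[Si](C)(C)C(C)(C)C | intermediate
24 | 7β-(tert-butyldimethylsilyloxy)-13,14,15,16-tetranorlabd-8(17)-en-12-ol | C=C1[C@H](CCO)[C@@]2(C)CCCC(C)(C)[C@@H]2C[C@@H]1O[Si](C)(C)C(C)(C)C | intermediate
25 | 7β-(tert-butyldimethylsilyloxy)-13,14,15,16-tetranorlabd-8(17)-en-12-al | C=C1[C@H](CC=O)[C@@]2(C)CCCC(C)(C)[C@@H]2C[C@@H]1O[Si](C)(C)C(C)(C)C | intermediate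
26 | 3-bromo-1,1-dimethoxypropane | COC(OC)CCBr | starting material
27 | triphenylphosphine | c1ccc(cc1)P(c1ccccc1)c1ccccc1 | starting material
28 | (3,3-dimethoxypropyl)triphenylphosphonium bromide | COC(OC)CC[P+](c1ccccc1)(c1ccccc1)c1ccccc1.[Br-] | intermediate
29 | ethyl formate | CCOC=O | starting material
30 | 4,4-dimethoxy-2-(triphenyl-λ5-phosphanylidene)butanal | O=CC(CC(OC)OC)=P(c1ccccc1)(c1ccccc1)c1ccccc1 | intermediate
31 | (12E)-7β-(tert-butyldimethylsilyloxy)-15,15-dimethoxylabda-8(17),12-dien-16-al | C=C1[C@H](C/C=C(/C=O)CC(OC)OC)[C@@]2(C)CCCC(C)(C)[C@@H]2C[C@@H]1O[Si](C)(C)C(C)(C)C | intermediate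
32 | (11S,12E)-11-hydroperoxy-7β-(tert-butyldimethylsilyloxy)-15,15-dimethoxylabda-8(17),12-dien-16-al | C=C1[C@H]([C@@H](OO)/C=C(/C=O)CC(OC)OC)[C@@]2(C)CCCC(C)(C)[C@@H]2C[C@@H]1O[Si](C)(C)C(C)(C)C | intermediate
33 | (11S,12E)-11-hydroperoxy-7β-hydroxylabda-8(17),12-diene-15,16-dial | C=C1[C@H]([C@@H](OO)/C=C(/C=O)CC=O)[C@@]2(C)CCCC(C)(C)[C@@H]2C[C@@H]1O | intermediate (not isolated)
34 | CNP0269954.2, (11S,15R)-11,15-epidioxy-7β,15-dihydroxylabda-8(17),12-dien-16-al | C=C1[C@H]([C@@H]2C=C(C=O)C[C@H](O)OO2)[C@@]2(C)CCCC(C)(C)[C@@H]2C[C@@H]1O | target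

**Step count**
Total: 21 steps. Longest linear sequence: 19 steps (steps 1–16 and 19–21).

**Three steps most likely to fail**

Step 20 (Proposed new method). The dienolate may take up oxygen at the α-carbon instead of C11, the product hydroperoxide may be dehydrated by base to the 11-ketone (Kornblum–DeLaMare pathway), the enal may self-condense, or facial selection at C11 may be weak. Fallback with known chemistry, from 31: soft enolization with TBSOTf and Et3N should give the silyl dienol ether F1. N-Bromosuccinimide at −78 °C should brominate its γ-terminus and give the 11-bromo enal F2 as a mixture of C11 epimers. Silver-assisted perhydrolysis (AgOCOCF3, anhydrous H2O2 in Et2O) should then exchange bromide for a hydroperoxy group and return to 32, the C11 epimers being separated at that stage.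

Step 12. The cyclization may be slow because the inside methyl disfavours the s-cis diene, it may leak to the cis-fused adduct through the exo-formyl transition state, or the aluminium reagent may ionize the allylic silyl ether. Fallback, from 19: acetalization with 1,2-bis(trimethylsilyloxy)ethane and catalytic TMSOTf at −78 °C should give the 1,3-dioxolane F3. The same silyl triflate should open F3 to a vinyl oxocarbenium ion, a much stronger dienophile, and the ionic intramolecular Diels–Alder reaction should give the dioxolane adduct F4 at low temperature. Mild aqueous acid (oxalic acid, THF/H2O) should then release aldehyde 20.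

Step 14. Hydrogen may also add to the exocyclic alkene, or the catalyst may move that alkene into the ring. Fallback, from 22: Bu4NF should give the allylic alcohol F5. Hydroxyl-directed epoxidation (VO(acac)2, t-BuOOH) should oxidize only the exocyclic alkene and give the epoxy alcohol F6 (configuration at C8 immaterial). Hydrogenation of the one remaining alkene (H2, RhCl(PPh3)3) should give the saturated epoxy alcohol F7, and TBSOTf with 2,6-lutidine the silyl ether F8. Deoxygenation of the epoxide with WCl6 and n-BuLi should restore the exocyclic alkene and return to 23.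

**Further compounds**
F1 | step 20 | silyl dienol ether of 31, (11E)-16-(tert-butyldimethylsilyloxy)-labda-8(17),11,13(16)-triene with 7β-silyloxy and 15,15-dimethoxy groups | C=C1[C@H](/C=C/C(=C/O[Si](C)(C)C(C)(C)C)CC(OC)OC)[C@@]2(C)CCCC(C)(C)[C@@H]2C[C@@H]1O[Si](C)(C)C(C)(C)C
F2 | step 20 | (12E)-11-bromo-7β-(tert-butyldimethylsilyloxy)-15,15-dimethoxylabda-8(17),12-dien-16-al (C11 epimers) | C=C1[C@H](C(Br)/C=C(/C=O)CC(OC)OC)[C@@]2(C)CCCC(C)(C)[C@@H]2C[C@@H]1O[Si](C)(C)C(C)(C)C
F3 | step 12 | 1,3-dioxolane acetal of trienal 19 | C1COC(O1)/C(C)=C/C[C@H](O[Si](C)(C)C(C)(C)C)C(=C)[C@@H](/C(C)=C/C=C)CCOCc1ccc(OC)cc1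
F4 | step 12 | 1,3-dioxolane acetal of adduct 20 | C=C1[C@H](CCOCc3ccc(OC)cc3)[C@@]2(C)C=CC[C@@](C)(C4OCCO4)[C@@H]2C[C@@H]1O[Si](C)(C)C(C)(C)C
F5 | step 14 | 12-(4-methoxybenzyloxy)-13,14,15,16-tetranorlabda-1,8(17)-dien-7β-ol | C=C1[C@H](CCOCc3ccc(OC)cc3)[C@@]2(C)C=CCC(C)(C)[C@@H]2C[C@@H]1O
F6 | step 14 | 8,17-epoxide of F5 | C1OC13[C@H](CCOCc4ccc(OC)cc4)[C@@]2(C)C=CCC(C)(C)[C@@H]2C[C@@H]3O
F7 | step 14 | 1,2-dihydro derivative of F6 | C1OC13[C@H](CCOCc4ccc(OC)cc4)[C@@]2(C)CCCC(C)(C)[C@@H]2C[C@@H]3O
F8 | step 14 | tert-butyldimethylsilyl ether of F7 | C1OC13[C@H](CCOCc4ccc(OC)cc4)[C@@]2(C)CCCC(C)(C)[C@@H]2C[C@@H]3O[Si](C)(C)C(C)(C)C
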